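## The problem

Germacranolide numbering is used for every compound, open-chain ones included: ring carbons C1–C10, lactone carbons C11–C13, C14 on C10, C15 on C4. The target 32 is a heliangolide: a ten-membered carbocycle with a trans-1,10-epoxide, a Z trisubstituted C4=C5 alkene and an α-methylene γ-lactone trans-fused across C6–C7. Six stereocentres lie on the ring (C1, C3, C6, C7, C8, C10) and two more in the (2S,3R)-2,3-dimethyloxirane-2-carboxylate on O8. In an open chain they form three groups too far apart to control one another: C1/C10, C3 (with a temporary C4 centre), and C7/C8. Only C6 sits next to a controlling centre, C7. The α-methylene lactone is a Michael acceptor, both epoxides and the allylic C3 alcohol are acid-sensitive (the 1,10-epoxide invites transannular attack by C4=C5), and the glycidic ester on O8 must survive the unmasking of the C12 carboxyl. The enabling feature is that the lactone oxygen on C6 is allylic to C4=C5. Both O–C6 and the C4=C5 π bond can therefore be drawn from a C5=C6 ring alkene that is lactonised by the C12 acid under electrophilic activation, with the electrophile then expelled toward C4–H.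

## Retrosynthesis

**32 back to 29 (C4=C5 π bond, O–Si).** Desilylation leads back to silyl ether 31. The Z C4=C5 alkene is traced to the C5 phenylselenide 29 through its selenoxide 30. A selenoxide eliminates syn and away from an oxygen-bearing carbon, so only C4–H can be lost. The alkene geometry then follows from the C4 and C5 configurations instead of from an olefination on a medium ring. The forward step needs C4–H syn to selenium, which is fixed two stages earlier.

**29 back to 28 (O–C6 and C5–Se; the lactone ring).** Cutting these two bonds opens the lactone and leaves the Z-5-ene acid 28. One ring and two stereocentres disappear, and C6 no longer has to be made as a separate carbinol centre. The alternative of acylating a preformed C6 alcohol would need that centre and the Z C4=C5 alkene to be built independently. The forward reaction must close 5-exo at C6 on the face dictated by C7.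

**28 back to 27 and 26 (C5=C6).** The ring is opened at C5=C6 to the seco-acid 27 with two vinyl groups. This bond is not an alkene in the target, so only its Z geometry matters, and Z is the favoured geometry of a cyclodecene. Closing at C7–C8 or C1–C2 instead would place the ring closure on a stereocentre-forming bond. Acid 27 comes from allyl ester 26. The allyl ester is chosen because zerovalent palladium removes it without touching the glycidic ester on O8. It must come off before metathesis, since its alkene would otherwise take part.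

**26 back to 24 and 8 (acyl C–O at O8).** The side chain is detached as (2S,3R)-2,3-dimethyloxirane-2-carboxylic acid 8, leaving hydroxy ester 24. Bringing in the epoxide ready-made avoids a late, unselective epoxidation of a tiglate next to other alkenes. Acid 8 goes back through epoxy alcohol 7 and tiglyl alcohol 6 to tiglic acid 5; a Sharpless epoxidation sets both centres.

**24 back to 22 and 4 (C7–C8).** This cut delivers the α-methylene carboxyl unit, the C6 vinyl group and both stereocentres C7 and C8 in one Barbier-type allylation of aldehyde 22 by dienyl bromide 4. The 7,8-syn relationship is the normal outcome of the closed transition state. Bromide 4 comes in two steps from allyl acrylate 1 and acrolein 2 via alcohol 3. The aldehyde face must be chosen by the C10 epoxide centre; this is the weakest control element of the plan.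

**22 back to 19 (C1–O and C10–O; oxidation level at C8).** Aldehyde 22 is traced through alcohol 21 and PMB ether 20 to the E-trisubstituted alkene 19. A Shi epoxidation sets C1 and C10 by catalyst control and leaves the terminal vinyl group alone. Placing the epoxide here, after the C3 alcohol is silylated, avoids a free hydroxyl next to an epoxide.

**19 back to 14 and 15 (C3–C4).** Silyl ether 19 comes from alcohol 18. Its syn C3-hydroxyl/C4-methyl pair and terminal vinyl group are the signature of a (Z)-crotylboration of aldehyde 14 with the reagent from cis-2-butene 15. The boron ligands set the absolute configuration, so no other stereocentre is needed at this stage.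

**14 back to 9 (C10–C14 and C1–C2).** Aldehyde 14 is the oxidation product of homoallylic alcohol 13. Alcohol 13 is assembled from PMB ether 10 of 3-butyn-1-ol 9 by methylalumination (C10–C14) and opening of ethylene oxide by the alkenyl aluminate (C1–C2). This fixes the E geometry that the epoxide later needs.

## Roads not taken

**Alternative 1:** The ring would be cut at C9–C10. The forward key step joins C10 of an E-alkenyl iodide to C9, the terminal carbon of a C8–C9 epoxide, under zerovalent nickel (from NiBr2, 2,2'-bipyridine and Mn, with NaI opening the epoxide to the iodohydrin). It gives A1, a 1(10)E,4Z-diene lactone with free C8 hydroxyl and C11 still unsubstituted.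
- Merits: both ring alkene geometries are fixed before closure, the lactone is already in place, and C8 comes from an enantiopure epoxide under absolute control. In these two respects it is better than the chosen plan, whose ring-alkene geometry depends on the closure and whose C8 depends on substrate bias.
- Weak points: the coupling runs through a primary β-hydroxyalkyl radical at C9 that must meet an alkenylnickel centre across a forming ten-membered ring. Reduction at C9, loss of the iodohydrin to a C8=C9 alkene and intermolecular coupling are the expected competitors, and this mode of closure has no macrocyclic counterpart at this ring size.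
- After A1 the route still needs α-methylenation next to a free or acylated C8 oxygen, and a chemo- and face-selective epoxidation of C1=C10 beside C4=C5 that only ring conformation can control.
- The chosen plan sets against it a ring closure with precedent at ring size ten, an epoxide installed by catalyst control on an open chain, and two steps from the key product 29 to 32.

**Alternative 2:** The ring would be cut at C2–C3 (and O–C1). The forward key step oxidises a Z-enal oxime at C3 with NaOCl to the nitrile oxide, which adds across a terminal C1=C2 alkene and gives the isoxazoline-bridged lactone A2.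
- Merits: ring closure and the masked C1-hydroxy/C3-keto pattern come in one stereospecific operation, and no skipped or β,γ-epoxy aldehyde is needed. On that point it is gentler than the chosen route.
- Weak points: at ring size ten the bridged and fused regiochemistries and furoxan dimerisation compete, and the C1 centre is set only by the folding of the chain.
- After A2 come N–O cleavage, a face-selective reduction of the C3 enone carbonyl, epoxide closure with inversion at C1 by the C10 oxygen, acylation at O8 and α-methylenation. These are several substrate-controlled stereochemical events and at least six further steps.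
- The chosen plan sets against it that C1, C10, C3 and C4 are fixed by reagents before cyclisation and that the finish after the key step is short.

**Alternative 3:** The cut is the C5–C10 bond of a cis-fused decalin. The forward key step irradiates a 3-silyloxy-1,3-cyclohexadiene embedded in that decalin lactone near 300 nm, and conrotatory opening gives the triene A3 with lactone, methylene and C8 ester already present.
- Merits: a decalin is far easier to build than a ten-membered ring, and the opening is stereospecific. In step economy up to the ring this road is better than the chosen one.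
- Weak points: the opening is a photoequilibrium; the triene can re-close thermally or undergo hydrogen shifts; the α-methylene lactone and the glycidic ester are exposed to ultraviolet light.
- After A3 the dienol ether must be hydrolysed without moving the C4=C5 alkene, the C3 ketone reduced from the correct face, and C1=C10 epoxidised selectively in a triene-derived ring. All of this relies on conformation control in a flexible ring.
- The chosen plan sets against it a thermal ring closure driven by loss of ethylene, no photolabile polyene, and reagent-controlled stereocentres.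

Key step: step 18

## Steps

Step 1
Reactants: 1 allyl acrylate; 2 acrolein
Product: 3 allyl 3-hydroxy-2-methylidenepent-4-enoate (racemic)
Conditions: DABCO (cat.), 1,4-dioxane/H2O, rt
Reagents that add atoms: none
Why: Morita–Baylis–Hillman reaction: the amine–acrylate zwitterion adds 1,2 to acrolein; the carbinol centre may be racemic because it becomes sp2 in step 2.

Step 2
Reactants: 3 allyl 3-hydroxy-2-methylidenepent-4-enoate
Product: 4 allyl (2Z)-2-(bromomethyl)penta-2,4-dienoate
Conditions: PBr3, Et2O, −10 → 0 °C
Reagents that add atoms: phosphorus tribromide, BrP(Br)Br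
Why: SN2' bromination of a Baylis–Hillman alcohol gives the conjugated (Z)-2-(bromomethyl)dienoate (vinyl group cis to CH2Br); any regioisomeric allylic bromide would lead to the same delocalised organoindium in step 14.

Step 3
Reactants: 5 tiglic acid
Product: 6 (2E)-2-methylbut-2-en-1-ol
Conditions: LiAlH4, Et2O, 0 °C → rt
Reagents that add atoms: none
Why: Hydride reduction of the conjugated acid to the allylic alcohol; the E geometry (the two methyl groups cis) is untouched.

Step 4
Reactants: 6 (2E)-2-methylbut-2-en-1-ol
Product: 7 [(2R,3R)-2,3-dimethyloxiran-2-yl]methanol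
Conditions: Ti(OiPr)4 (cat.), D-(−)-diethyl tartrate (cat.), t-BuOOH, 4 Å MS, CH2Cl2, −20 °C
Reagents that add atoms: tert-butyl hydroperoxide, CC(C)(C)OO
Why: Sharpless asymmetric epoxidation of a trisubstituted E-allylic alcohol; the D-tartrate ligand directs oxygen to the face that gives the (2R,3R) epoxy alcohol, and both side-chain stereocentres are set here.

Step 5
Reactants: 7 [(2R,3R)-2,3-dimethyloxiran-2-yl]methanol
Product: 8 (2S,3R)-2,3-dimethyloxirane-2-carboxylic acid
Conditions: RuCl3·xH2O (cat.), NaIO4, MeCN/EtOAc/H2O, 0 °C → rt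
Reagents that add atoms: water, O
Why: Ruthenium tetroxide oxidation of a primary epoxy alcohol to the glycidic acid through the aldehyde hydrate; no stereocentre is touched (the C2 descriptor changes only through priorities), and the acid is used promptly.

Step 6
Reactants: 9 3-butyn-1-ol
Product: 10 1-[(but-3-yn-1-yloxy)methyl]-4-methoxybenzene
Conditions: NaH, PMBCl, Bu4NI (cat.), THF, 0 °C → rt
Reagents that add atoms: 4-methoxybenzyl chloride, COc1ccc(CCl)cc1
Why: Williamson etherification; one equivalent of base deprotonates the hydroxyl, not the much less acidic alkyne C–H.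

Step 7
Reactants: 10 1-[(but-3-yn-1-yloxy)methyl]-4-methoxybenzene
Product: 13 (3E)-6-[(4-methoxybenzyl)oxy]-4-methylhex-3-en-1-ol, via (E)-alkenyldimethylalane 11 (not isolated), via lithium alkenyl(butyl)dimethylaluminate 12 (not isolated)
Conditions: Me3Al, Cp2ZrCl2 (0.25 equiv), CH2Cl2, 0 °C → rt; evaporate; n-BuLi, THF/hexane, −78 °C; ethylene oxide, −78 °C → rt
Reagents that add atoms: trimethylaluminium, C[Al](C)C; ethylene oxide, C1CO1
Why: Zirconium-catalysed carboalumination (Negishi) adds methyl and aluminium syn with methyl on the internal carbon; the aluminate opens ethylene oxide with retention, which fixes the E trisubstituted C1=C10 alkene.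

Step 8
Reactants: 13 (3E)-6-[(4-methoxybenzyl)oxy]-4-methylhex-3-en-1-ol
Product: 14 (3E)-6-[(4-methoxybenzyl)oxy]-4-methylhex-3-enal
Conditions: Dess–Martin periodinane, NaHCO3, CH2Cl2, 0 °C; crude aldehyde used at once
Reagents that add atoms: none
Why: Buffered Dess–Martin oxidation is neutral enough to give the skipped enal without moving the alkene into conjugation, provided it is used immediately and cold.

Step 9
Reactants: 14 (3E)-6-[(4-methoxybenzyl)oxy]-4-methylhex-3-enal; 15 cis-2-butene
Product: 18 (3S,4S,6E)-9-[(4-methoxybenzyl)oxy]-3,7-dimethylnona-1,6-dien-4-ol, via (Z)-crotylpotassium 16 (not isolated), via (Z)-crotylbis[(+)-isopinocampheyl]borane 17 (not isolated)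
Conditions: 15, KOt-Bu, n-BuLi, THF, −78 → −45 °C; (+)-Ipc2BOMe, −78 °C; BF3·OEt2; 14, −78 °C; then NaOH, H2O2, 0 °C → rt
Reagents that add atoms: none
Why: Brown crotylboration through a closed chair transition state: the Z-crotyl geometry gives the syn hydroxyl/methyl pair, and the (+)-isopinocampheyl ligands (from (−)-α-pinene) direct attack to the Re face of the aldehyde, setting C3 (S, target numbering) and C4 under reagent control.

Step 10
Reactants: 18 (3S,4S,6E)-9-[(4-methoxybenzyl)oxy]-3,7-dimethylnona-1,6-dien-4-ol
Product: 19 tert-butyl{[(3S,4S,6E)-9-[(4-methoxybenzyl)oxy]-3,7-dimethylnona-1,6-dien-4-yl]oxy}dimethylsilane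
Conditions: TBSOTf, 2,6-lutidine, CH2Cl2, −78 °C
Reagents that add atoms: tert-butyldimethylsilyl trifluoromethanesulfonate, CC(C)(C)[Si](C)(C)OS(=O)(=O)C(F)(F)F
Why: Standard silylation of a hindered secondary alcohol; done before the epoxide is present, so the Lewis-acidic triflate has nothing to open.

Step 11
Reactants: 19 tert-butyl{[(3S,4S,6E)-9-[(4-methoxybenzyl)oxy]-3,7-dimethylnona-1,6-dien-4-yl]oxy}dimethylsilane
Product: 20 (2R,3R)-2-{2-[(4-methoxybenzyl)oxy]ethyl}-2-methyl-3-[(2S,3S)-2-(tert-butyldimethylsilyloxy)-3-methylpent-4-en-1-yl]oxirane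
Conditions: Shi ketone (D-fructose-derived, 0.3 equiv), Oxone, K2CO3, Bu4NHSO4, Na2B4O7/Na2EDTA buffer, MeCN/CH2(OMe)2, 0 °C
Reagents that add atoms: potassium peroxymonosulfate (Oxone), [K+].[O-]S(=O)(=O)OO
Why: Shi epoxidation: the chiral dioxirane reacts through a spiro transition state with the electron-rich E-trisubstituted alkene and gives the (1R,10R) epoxide (target numbering) by catalyst control; the monosubstituted vinyl group is too unreactive to compete.

Step 12
Reactants: 20 (2R,3R)-2-{2-[(4-methoxybenzyl)oxy]ethyl}-2-methyl-3-[(2S,3S)-2-(tert-butyldimethylsilyloxy)-3-methylpent-4-en-1-yl]oxirane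
Product: 21 2-{(2R,3R)-3-[(2S,3S)-2-(tert-butyldimethylsilyloxy)-3-methylpent-4-en-1-yl]-2-methyloxiran-2-yl}ethan-1-ol
Conditions: DDQ, CH2Cl2/pH 7 phosphate buffer, 0 °C
Reagents that add atoms: none
Why: Oxidative cleavage of the 4-methoxybenzyl ether; the buffer keeps the acidic hydroquinone from opening the epoxide, and silyl ether and vinyl group are inert.

Step 13
Reactants: 21 2-{(2R,3R)-3-[(2S,3S)-2-(tert-butyldimethylsilyloxy)-3-methylpent-4-en-1-yl]-2-methyloxiran-2-yl}ethan-1-ol
Product: 22 {(2R,3R)-3-[(2S,3S)-2-(tert-butyldimethylsilyloxy)-3-methylpent-4-en-1-yl]-2-methyloxiran-2-yl}acetaldehyde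
Conditions: Dess–Martin periodinane, NaHCO3, CH2Cl2, 0 °C; used at once
Reagents that add atoms: none
Why: Buffered Dess–Martin oxidation; the β,γ-epoxy aldehyde is prone to base-induced opening to the hydroxy enal and is therefore carried on without chromatography.

Step 14
Reactants: 22 {(2R,3R)-3-[(2S,3S)-2-(tert-butyldimethylsilyloxy)-3-methylpent-4-en-1-yl]-2-methyloxiran-2-yl}acetaldehyde; 4 allyl (2Z)-2-(bromomethyl)penta-2,4-dienoate
Product: 24 allyl (3R,4R)-3-ethenyl-4-hydroxy-2-methylidene-5-{(2R,3R)-3-[(2S,3S)-2-(tert-butyldimethylsilyloxy)-3-methylpent-4-en-1-yl]-2-methyloxiran-2-yl}pentanoate, via allylindium dibromide 23 (not isolated)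
Conditions: indium powder, THF/H2O (1:1), rt
Reagents that add atoms: none
Why: Indium-mediated Barbier allylation with a 3-substituted 2-(bromomethyl)acrylate: attack through the γ-carbon (C7) in a closed chair with the vinyl group cis to the CH2–In terminus gives the 7,8-syn adduct with the C6 vinyl and the α-methylene ester on C7; the aldehyde face is chosen by 1,3-induction from the C10 epoxide oxygen (C8–O anti to C10–O with the C1 arm as the large group), which is expected to be the weakest selectivity of the route; near-neutral aqueous conditions spare the epoxide and leave the hydroxy ester unlactonised.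

Step 15
Reactants: 24 allyl (3R,4R)-3-ethenyl-4-hydroxy-2-methylidene-5-{(2R,3R)-3-[(2S,3S)-2-(tert-butyldimethylsilyloxy)-3-methylpent-4-en-1-yl]-2-methyloxiran-2-yl}pentanoate; 8 (2S,3R)-2,3-dimethyloxirane-2-carboxylic acid
Product: 26 allyl (3R,4R)-4-{[(2S,3R)-2,3-dimethyloxirane-2-carbonyl]oxy}-3-ethenyl-2-methylidene-5-{(2R,3R)-3-[(2S,3S)-2-(tert-butyldimethylsilyloxy)-3-methylpent-4-en-1-yl]-2-methyloxiran-2-yl}pentanoate, via 2,4,6-trichlorobenzoic mixed anhydride 25 (not isolated)
Conditions: 8, 2,4,6-trichlorobenzoyl chloride, Et3N, THF, 0 °C; then 24, DMAP, toluene, rt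
Reagents that add atoms: none
Why: Yamaguchi esterification: DMAP attacks the aliphatic carbonyl of the mixed anhydride and the acylpyridinium acylates the hindered C8 hydroxyl with retention (the C8–O bond is not broken); the conjugated, hindered allyl ester should resist intramolecular transesterification.

Step 16
Reactants: 26 allyl (3R,4R)-4-{[(2S,3R)-2,3-dimethyloxirane-2-carbonyl]oxy}-3-ethenyl-2-methylidene-5-{(2R,3R)-3-[(2S,3S)-2-(tert-butyldimethylsilyloxy)-3-methylpent-4-en-1-yl]-2-methyloxiran-2-yl}pentanoate
Product: 27 (3R,4R)-4-{[(2S,3R)-2,3-dimethyloxirane-2-carbonyl]oxy}-3-ethenyl-2-methylidene-5-{(2R,3R)-3-[(2S,3S)-2-(tert-butyldimethylsilyloxy)-3-methylpent-4-en-1-yl]-2-methyloxiran-2-yl}pentanoic acid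
Conditions: Pd(PPh3)4 (5 mol %), N-methylaniline, THF, rt
Reagents that add atoms: none
Why: Tsuji–Trost deallylation: zerovalent palladium ionises only the allyl ester (no other allylic leaving group and no vinyl epoxide is present) and the weakly nucleophilic aniline traps the allyl unit without adding to the acrylate or opening an epoxide; the glycidic ester on O8 is untouched.

Step 17
Reactants: 27 (3R,4R)-4-{[(2S,3R)-2,3-dimethyloxirane-2-carbonyl]oxy}-3-ethenyl-2-methylidene-5-{(2R,3R)-3-[(2S,3S)-2-(tert-butyldimethylsilyloxy)-3-methylpent-4-en-1-yl]-2-methyloxiran-2-yl}pentanoic acid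
Product: 28 (1R,3S,4S,7R,8R,10R)-3-(tert-butyldimethylsilyloxy)-8-[(2S,3R)-2,3-dimethyloxirane-2-carbonyloxy]-1,10-epoxygermacra-5Z,11(13)-dien-12-oic acid
Conditions: second-generation Grubbs catalyst RuCl2(=CHPh)(PCy3)(H2IMes) (10 mol %), 1,4-benzoquinone, CH2Cl2 (1 mM), 40 °C
Reagents that add atoms: none
Why: Ring-closing metathesis of the two monosubstituted vinyl groups with loss of ethylene; the electron-poor 1,1-disubstituted acrylic alkene is a poor partner, the free acid is tolerated, and reversible metathesis should favour the Z cyclodecene, the more stable geometry at this ring size.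

Step 18
Reactants: 28 (1R,3S,4S,7R,8R,10R)-3-(tert-butyldimethylsilyloxy)-8-[(2S,3R)-2,3-dimethyloxirane-2-carbonyloxy]-1,10-epoxygermacra-5Z,11(13)-dien-12-oic acid
Product: 29 (1R,3S,4R,5S,6S,7R,8R,10R)-3-(tert-butyldimethylsilyloxy)-8-[(2S,3R)-2,3-dimethyloxirane-2-carbonyloxy]-1,10-epoxy-5-(phenylselanyl)germacr-11(13)-en-12,6-olide
Conditions: N-(phenylseleno)phthalimide, CH2Cl2, 0 °C → rt
Reagents that add atoms: N-(phenylseleno)phthalimide, O=C1c2ccccc2C(=O)N1[Se]c1ccccc1
Why: The reagent transfers PhSe+ reversibly to the only nucleophilic alkene, Z-C5=C6, and the C12 carboxyl opens the seleniranium ion at C6; the closest known reaction type is the phenylselenolactonisation of γ,δ-unsaturated acids. The γ-lactone closes in the 5-exo mode (O–C6), preferred over 6-endo attack at C5 for a 1,2-disubstituted alkene. C6 is controlled by C7: allylic 1,3-strain across the Z alkene holds C7–H in the alkene plane, so the C11 arm lies on one face and the carboxyl can reach C6 only from that face, which places H6 trans to H7 (trans-fused lactone). C5 follows stereospecifically from anti addition to the Z alkene, selenium ending on the face opposite the lactone oxygen. The step needs π-face selectivity; because selenium transfer is reversible, ions formed on the unproductive face revert and only the one that C7 allows to cyclise is drained. The α-methylene acid is electron-poor and inert to PhSe+, and the only by-product is neutral phthalimide, so both epoxides and the silyl ether are spared. The selenide so formed has C4–H available syn to selenium, as step 19 requires.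

Step 19
Reactants: 29 (1R,3S,4R,5S,6S,7R,8R,10R)-3-(tert-butyldimethylsilyloxy)-8-[(2S,3R)-2,3-dimethyloxirane-2-carbonyloxy]-1,10-epoxy-5-(phenylselanyl)germacr-11(13)-en-12,6-olide
Product: 31 (1R,3S,6R,7R,8R,10R)-3-(tert-butyldimethylsilyloxy)-8-[(2S,3R)-2,3-dimethyloxirane-2-carbonyloxy]-1,10-epoxygermacra-4Z,11(13)-dien-12,6-olide, via selenoxide 30 (not isolated)
Conditions: 30% aq. H2O2, pyridine, CH2Cl2, 0 °C → rt
Reagents that add atoms: none
Why: Selenoxide syn-elimination: oxidation at selenium is fast at 0 °C; elimination avoids the oxygen-bearing C6 and takes C4–H, and with the C4 and C5 configurations fixed earlier the syn-periplanar geometry brings C3 and C6 cis, giving the Z C4=C5 alkene stereospecifically; pyridine buffers the selenium acids.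

Step 20
Reactants: 31 (1R,3S,6R,7R,8R,10R)-3-(tert-butyldimethylsilyloxy)-8-[(2S,3R)-2,3-dimethyloxirane-2-carbonyloxy]-1,10-epoxygermacra-4Z,11(13)-dien-12,6-olide
Product: 32 (1R,3S,6R,7R,8R,10R)-8-[(2S,3R)-2,3-dimethyloxirane-2-carbonyloxy]-1,10-epoxy-3-hydroxygermacra-4Z,11(13)-dien-12,6-olide (CNP0268255.5)
Conditions: HF·pyridine, pyridine, THF, 0 °C → rt
Reagents that add atoms: none
Why: Fluoride-mediated desilylation buffered with excess pyridine, conditions mild enough for trisubstituted epoxides, a glycidic ester and an α-methylene lactone; no stereocentre is involved.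

## Compound list

1 | allyl acrylate | C=CC(=O)OCC=C | starting material
2 | acrolein | C=CC=O | starting material
3 | allyl 3-hydroxy-2-methylidenepent-4-enoate (racemic) | C=CC(O)C(=C)C(=O)OCC=C | intermediate
4 | allyl (2Z)-2-(bromomethyl)penta-2,4-dienoate | C=CCOC(=O)/C(CBr)=C/C=C | intermediate
5 | tiglic acid | C/C=C(\C)C(=O)O | starting material
6 | (2E)-2-methylbut-2-en-1-ol | C/C=C(\C)CO | intermediate
7 | [(2R,3R)-2,3-dimethyloxiran-2-yl]methanol | OC[C@@]1(C)O[C@@H]1C | intermediate
8 | (2S,3R)-2,3-dimethyloxirane-2-carboxylic acid | O=C(O)[C@@]1(C)O[C@@H]1C | intermediate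
9 | 3-butyn-1-ol | C#CCCO | starting material
10 | 1-[(but-3-yn-1-yloxy)methyl]-4-methoxybenzene | C#CCCOCc1ccc(OC)cc1 | intermediate
11 | dimethyl{(1E)-4-[(4-methoxybenzyl)oxy]-2-methylbut-1-en-1-yl}alane | C[Al](C)/C=C(\C)CCOCc1ccc(OC)cc1 | intermediate (not isolated)
12 | lithium butyl(dimethyl){(1E)-4-[(4-methoxybenzyl)oxy]-2-methylbut-1-en-1-yl}aluminate | [Li+].CCCC[Al-](C)(C)/C=C(\C)CCOCc1ccc(OC)cc1 | intermediate (not isolated)
13 | (3E)-6-[(4-methoxybenzyl)oxy]-4-methylhex-3-en-1-ol | OCC/C=C(\C)CCOCc1ccc(OC)cc1 | intermediate
14 | (3E)-6-[(4-methoxybenzyl)oxy]-4-methylhex-3-enal | O=CC/C=C(\C)CCOCc1ccc(OC)cc1 | intermediate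
15 | cis-2-butene | C/C=C\C | starting material
16 | (Z)-crotylpotassium | [K+].[CH2-]/C=C\C | intermediate (not isolated)
17 | (Z)-crotylbis[(+)-isopinocampheyl]borane | C/C=C\CB([C@@H]1[C@@H](C)[C@@H]2C[C@H](C1)C2(C)C)[C@@H]1[C@@H](C)[C@@H]2C[C@H](C1)C2(C)C | intermediate (not isolated)
18 | (3S,4S,6E)-9-[(4-methoxybenzyl)oxy]-3,7-dimethylnona-1,6-dien-4-ol | C=C[C@H](C)[C@@H](O)C/C=C(\C)CCOCc1ccc(OC)cc1 | intermediate
19 | tert-butyl{[(3S,4S,6E)-9-[(4-methoxybenzyl)oxy]-3,7-dimethylnona-1,6-dien-4-yl]oxy}dimethylsilane | C=C[C@H](C)[C@@H](O[Si](C)(C)C(C)(C)C)C/C=C(\C)CCOCc1ccc(OC)cc1 | intermediate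
20 | (2R,3R)-2-{2-[(4-methoxybenzyl)oxy]ethyl}-2-methyl-3-[(2S,3S)-2-(tert-butyldimethylsilyloxy)-3-methylpent-4-en-1-yl]oxirane | COc1ccc(COCC[C@@]2(C)O[C@@H]2C[C@H](O[Si](C)(C)C(C)(C)C)[C@@H](C)C=C)cc1 | intermediate
21 | 2-{(2R,3R)-3-[(2S,3S)-2-(tert-butyldimethylsilyloxy)-3-methylpent-4-en-1-yl]-2-methyloxiran-2-yl}ethan-1-ol | OCC[C@@]1(C)O[C@@H]1C[C@H](O[Si](C)(C)C(C)(C)C)[C@@H](C)C=C | intermediate
22 | {(2R,3R)-3-[(2S,3S)-2-(tert-butyldimethylsilyloxy)-3-methylpent-4-en-1-yl]-2-methyloxiran-2-yl}acetaldehyde | O=CC[C@@]1(C)O[C@@H]1C[C@H](O[Si](C)(C)C(C)(C)C)[C@@H](C)C=C | intermediate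
23 | [(2Z)-2-(allyloxycarbonyl)penta-2,4-dien-1-yl]indium dibromide (representative form of the allylindium reagent) | C=CCOC(=O)/C(C[In](Br)Br)=C/C=C | intermediate (not isolated)
24 | allyl (3R,4R)-3-ethenyl-4-hydroxy-2-methylidene-5-{(2R,3R)-3-[(2S,3S)-2-(tert-butyldimethylsilyloxy)-3-methylpent-4-en-1-yl]-2-methyloxiran-2-yl}pentanoate | C=C(C(=O)OCC=C)[C@@H](C=C)[C@H](O)C[C@@]1(C)O[C@@H]1C[C@H](O[Si](C)(C)C(C)(C)C)[C@@H](C)C=C | intermediate
25 | (2S,3R)-2,3-dimethyloxirane-2-carboxylic 2,4,6-trichlorobenzoic anhydride | O=C(OC(=O)[C@@]1(C)O[C@@H]1C)c1c(Cl)cc(Cl)cc1Cl | intermediate (not isolated)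
26 | allyl (3R,4R)-4-{[(2S,3R)-2,3-dimethyloxirane-2-carbonyl]oxy}-3-ethenyl-2-methylidene-5-{(2R,3R)-3-[(2S,3S)-2-(tert-butyldimethylsilyloxy)-3-methylpent-4-en-1-yl]-2-methyloxiran-2-yl}pentanoate | C=C(C(=O)OCC=C)[C@@H](C=C)[C@H](OC(=O)[C@@]1(C)O[C@@H]1C)C[C@@]1(C)O[C@@H]1C[C@H](O[Si](C)(C)C(C)(C)C)[C@@H](C)C=C | intermediate
27 | (3R,4R)-4-{[(2S,3R)-2,3-dimethyloxirane-2-carbonyl]oxy}-3-ethenyl-2-methylidene-5-{(2R,3R)-3-[(2S,3S)-2-(tert-butyldimethylsilyloxy)-3-methylpent-4-en-1-yl]-2-methyloxiran-2-yl}pentanoic acid | C=C(C(=O)O)[C@@H](C=C)[C@H](OC(=O)[C@@]1(C)O[C@@H]1C)C[C@@]1(C)O[C@@H]1C[C@H](O[Si](C)(C)C(C)(C)C)[C@@H](C)C=C | intermediate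
28 | (1R,3S,4S,7R,8R,10R)-3-(tert-butyldimethylsilyloxy)-8-[(2S,3R)-2,3-dimethyloxirane-2-carbonyloxy]-1,10-epoxygermacra-5Z,11(13)-dien-12-oic acid | C=C(C(=O)O)[C@@H]1[C@H](OC(=O)[C@@]2(C)O[C@@H]2C)C[C@@]2(C)O[C@@H]2C[C@H](O[Si](C)(C)C(C)(C)C)[C@@H](C)/C=C\1 | intermediate
29 | (1R,3S,4R,5S,6S,7R,8R,10R)-3-(tert-butyldimethylsilyloxy)-8-[(2S,3R)-2,3-dimethyloxirane-2-carbonyloxy]-1,10-epoxy-5-(phenylselanyl)germacr-11(13)-en-12,6-olide | C=C1C(=O)O[C@@H]2[C@@H]([Se]c3ccccc3)[C@H](C)[C@@H](O[Si](C)(C)C(C)(C)C)C[C@H]3O[C@]3(C)C[C@@H](OC(=O)[C@@]3(C)O[C@@H]3C)[C@@H]12 | intermediate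
30 | selenoxide of 29 (mixture at selenium) | C=C1C(=O)O[C@@H]2[C@@H]([Se](=O)c3ccccc3)[C@H](C)[C@@H](O[Si](C)(C)C(C)(C)C)C[C@H]3O[C@]3(C)C[C@@H](OC(=O)[C@@]3(C)O[C@@H]3C)[C@@H]12 | intermediate (not isolated)
31 | (1R,3S,6R,7R,8R,10R)-3-(tert-butyldimethylsilyloxy)-8-[(2S,3R)-2,3-dimethyloxirane-2-carbonyloxy]-1,10-epoxygermacra-4Z,11(13)-dien-12,6-olide | C=C1C(=O)O[C@@H]2/C=C(/C)[C@@H](O[Si](C)(C)C(C)(C)C)C[C@H]3O[C@]3(C)C[C@@H](OC(=O)[C@@]3(C)O[C@@H]3C)[C@@H]12 | intermediate
32 | (1R,3S,6R,7R,8R,10R)-8-[(2S,3R)-2,3-dimethyloxirane-2-carbonyloxy]-1,10-epoxy-3-hydroxygermacra-4Z,11(13)-dien-12,6-olide | C=C1C(=O)O[C@@H]2/C=C(/C)[C@@H](O)C[C@H]3O[C@]3(C)C[C@@H](OC(=O)[C@@]3(C)O[C@@H]3C)[C@@H]12 | target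

## Step count and least certain steps

Total: 20 steps. Longest linear sequence: 15 steps (steps 6–20, from 3-butyn-1-ol 9); the bromide (steps 1–2) and the epoxy acid (steps 3–5) are side branches.

**Step 18 (key step).** Loss of regio- or face control is the main danger. The ten-membered ring may populate conformers in which the C7–H bond is not held in the alkene plane, so that capture occurs at C5 (6-endo) or on the other face. The 1,10-epoxide oxygen could also intercept the seleniranium ion across the ring. Fallback, setting out from 28: epoxidise the C5=C6 alkene with dimethyldioxirane on the exposed face anti to the C11 arm to give the 5,6-epoxy acid F1. The C12 carboxyl opens it at C6 with inversion (spontaneously or with a trace of pyridinium tosylate) to the 5-hydroxy trans-lactone F2. Burgess reagent then dehydrates F2 by syn-elimination toward C4–H, which has the same stereochemical requirement as the selenoxide, and the sequence comes back to the route at 31.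

**Step 14.** Poor facial selectivity at the aldehyde is likely, because the only nearby stereocentre is the quaternary epoxide carbon C10, whose two carbon substituents differ little. The 7,8-syn relationship itself is not in doubt.

**Step 17.** Closure to the wrong alkene geometry, or oligomerisation, may occur. Both vinyl groups carry allylic branches, and the energy gap between the E and Z isomers of this epoxide-containing cyclodecene is not known; dilution answers oligomerisation but not geometry. Fallback, setting out from 27: if the (5E)-ring acid F3 is what forms, iodolactonisation (I2, NaHCO3, MeCN) by anti addition gives the C5-epimeric iodolactone F4. Dehydroiodination of F4 with DBU is an anti elimination toward C4–H; its stereochemical demand is complementary to that of the selenoxide, so it again delivers the Z C4=C5 alkene. This comes back to the route at 31.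

**Step 9 (with the aldehyde from step 8).** The skipped enal 14 may isomerise into conjugation before the crotyl group is transferred, because the C2 protons are both allylic and α to the carbonyl. Fallback, setting out from 13: change the order so that no skipped enal is formed. Shi epoxidation of 13 gives epoxy alcohol F5, buffered Dess–Martin oxidation gives epoxy aldehyde F6, and the same (Z)-crotylborane 17 gives epoxy homoallylic alcohol F7. Silylation of F7 with TBSCl and imidazole in DMF comes back to the route at 20.

## Further compounds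

F1 | step 18 | (1R,3S,4S,7R,8R,10R)-3-(tert-butyldimethylsilyloxy)-8-[(2S,3R)-2,3-dimethyloxirane-2-carbonyloxy]-1,10:5,6-diepoxygermacr-11(13)-en-12-oic acid (cis-5,6-epoxide anti to the C11 arm) | C=C(C(=O)O)[C@@H]1[C@H](OC(=O)[C@@]2(C)O[C@@H]2C)C[C@@]2(C)O[C@@H]2C[C@H](O[Si](C)(C)C(C)(C)C)[C@@H](C)[C@@H]2O[C@H]12
F2 | step 18 | 5-hydroxy analogue of 29 (hydroxyl in place of phenylselanyl, same configuration at C5) | C=C1C(=O)O[C@@H]2[C@@H](O)[C@H](C)[C@@H](O[Si](C)(C)C(C)(C)C)C[C@H]3O[C@]3(C)C[C@@H](OC(=O)[C@@]3(C)O[C@@H]3C)[C@@H]12
F3 | step 17 | (5E) isomer of 28 | C=C(C(=O)O)[C@@H]1[C@H](OC(=O)[C@@]2(C)O[C@@H]2C)C[C@@]2(C)O[C@@H]2C[C@H](O[Si](C)(C)C(C)(C)C)[C@@H](C)/C=C/1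
F4 | step 17 | 5-iodo trans-lactone, C5 epimeric to 29 (iodine in place of phenylselanyl) | C=C1C(=O)O[C@@H]2[C@H](I)[C@H](C)[C@@H](O[Si](C)(C)C(C)(C)C)C[C@H]3O[C@]3(C)C[C@@H](OC(=O)[C@@]3(C)O[C@@H]3C)[C@@H]12
F5 | step 9 | 2-[(2R,3R)-3-{2-[(4-methoxybenzyl)oxy]ethyl}-3-methyloxiran-2-yl]ethan-1-ol | COc1ccc(COCC[C@@]2(C)O[C@@H]2CCO)cc1
F6 | step 9 | [(2R,3R)-3-{2-[(4-methoxybenzyl)oxy]ethyl}-3-methyloxiran-2-yl]acetaldehyde | COc1ccc(COCC[C@@]2(C)O[C@@H]2CC=O)cc1
F7 | step 9 | (2S,3S)-1-[(2R,3R)-3-{2-[(4-methoxybenzyl)oxy]ethyl}-3-methyloxiran-2-yl]-3-methylpent-4-en-2-ol | COc1ccc(COCC[C@@]2(C)O[C@@H]2C[C@H](O)[C@@H](C)C=C)cc1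
A1 | alternative 1 | ten-membered 1(10)E,4Z-diene 12,6-lactone with 3-O-TBS, free C8 hydroxyl and unsubstituted C11 | C1C(=O)O[C@@H]2/C=C(/C)[C@@H](O[Si](C)(C)C(C)(C)C)C/C=C(\C)C[C@@H](O)[C@@H]12
A2 | alternative 2 | isoxazoline-bridged (C3=N, O–C1) ten-membered 12,6-lactone with 10-O-TES and 8-O-TBS | C1C(=O)O[C@@H]2/C=C(/C)C3=NO[C@@H](C3)[C@@](O[Si](CC)(CC)CC)(C)C[C@@H](O[Si](C)(C)C(C)(C)C)[C@@H]12
A3 | alternative 3 | ten-membered 1(10)E,2E,4Z-triene α-methylene 12,6-lactone with C3 silyl enol ether and the C8 epoxy ester | C=C1C(=O)O[C@@H]2/C=C(/C)\C(O[Si](C)(C)C(C)(C)C)=C/C=C(\C)C[C@@H](OC(=O)[C@@]3(C)O[C@@H]3C)[C@@H]12
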